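**Plan**

1. Retrosynthesis: both pyran rings are opened first, each at its O1–C2 bond (and with it C4–C4a), which leads back to an acyclic bis(aryl 1,1-dimethylpropargyl ether); the C(sp3)–C(sp2) bond between the stereocentre and the alkene is cut next, giving a racemic benzylic chloride and an (E)-alkenyl bromide, both from 4-hydroxy-2-methoxybenzaldehyde.
2. Enabling feature: each pyran ring (O1–C2Me2–C3=C4–C4a=C8a) is a benzo-fused 2H-pyran, the closed valence tautomer of a cis-dienone O=C8a–C4a=C4–C3=C2Me2. That dienone is reachable from an ether on O1 because C4a is a free C–H ortho to that oxygen and para to the methoxy group.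
3. Forward order: the chain is joined first by a nickel-catalysed coupling of the two arene fragments (ring A on the alkene, ring B on the stereocentre); both pyran rings then arise together in the last step.
4. Stereochemistry: the single (S) centre is set by the chiral nickel catalyst in the stereoconvergent coupling; the E-alkene comes from the Takai olefination and is retained.

Key step: step 8

Remark: in step 8 the two aryl propargyl ether arms should react independently; intermediates 11–13 are written for the case in which both arms have reached the same stage.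

**Step 1**
Reactants: 1 4-hydroxy-2-methoxybenzaldehyde
Product: 2 4-formyl-3-methoxyphenyl pivalate
Conditions: pivaloyl chloride, Et3N, DMAP (cat.), CH2Cl2, 0 °C to rt
Reagents that add atoms: pivaloyl chloride, CC(C)(C)C(Cl)=O
Why: DMAP-catalysed O-acylation of the phenol should be clean, and the pivalate lowers the donor strength of the para oxygen so that the later benzylic chloride is tame.

**Step 2**
Reactants: 2 4-formyl-3-methoxyphenyl pivalate
Product: 4 (E)-4-(2-bromoethenyl)-3-methoxyphenyl pivalate, via bromochromium alkoxide adduct 3 (not isolated)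
Conditions: CrBr2 (6 equiv), CHBr3 (2 equiv), THF, 50 °C
Reagents that add atoms: bromoform, BrC(Br)Br
Why: Takai olefination, in which the geminal dichromium reagent from bromoform and divalent chromium adds to the aldehyde and the adduct eliminates to the E-alkenyl bromide; the all-bromide chromium salt avoids halide exchange.

**Step 3**
Reactants: 2 4-formyl-3-methoxyphenyl pivalate
Product: 5 rac-4-(1-hydroxyethyl)-3-methoxyphenyl pivalate
Conditions: MeMgBr (1.1 equiv), THF, −78 °C; then aq NH4Cl
Reagents that add atoms: methylmagnesium bromide, C[Mg]Br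
Why: Grignard addition, in which the aldehyde should react far faster than the hindered aryl pivalate at −78 °C; the new centre may be racemic because step 5 is stereoconvergent.

**Step 4**
Reactants: 5 rac-4-(1-hydroxyethyl)-3-methoxyphenyl pivalate
Product: 7 rac-4-(1-chloroethyl)-3-methoxyphenyl pivalate, via benzylic chlorosulfite 6 (not isolated)
Conditions: SOCl2 (1.5 equiv), CH2Cl2, 0 °C; concentrated and used crude
Reagents that add atoms: thionyl chloride, O=S(Cl)Cl
Why: deoxychlorination of a secondary benzylic alcohol through its chlorosulfite, helped by the ortho-methoxy group, while the para-pivalate should hold back loss of HCl to the styrene.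

**Step 5**
Reactants: 4 (E)-4-(2-bromoethenyl)-3-methoxyphenyl pivalate; 7 rac-4-(1-chloroethyl)-3-methoxyphenyl pivalate
Product: 8 4-[(1E,3S)-3-[2-methoxy-4-(pivaloyloxy)phenyl]but-1-en-1-yl]-3-methoxyphenyl pivalate
Conditions: NiCl2(dme) (10 mol %), chiral cyclopropane-1,1-diyl-bridged bis(indano-oxazoline) ligand (11 mol %), Mn powder (3 equiv), NaI (0.5 equiv), DMA, 0 °C
Reagents that add atoms: none
Why: nickel-catalysed asymmetric reductive cross-electrophile coupling of an alkenyl bromide with a racemic secondary benzylic chloride, in which the benzylic radical is captured by the chiral alkenylnickel species and reductive elimination sets the (S) centre under ligand control with the E geometry retained; the ligand antipode that delivers (S) is used, both being available.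

**Step 6**
Reactants: 8 4-[(1E,3S)-3-[2-methoxy-4-(pivaloyloxy)phenyl]but-1-en-1-yl]-3-methoxyphenyl pivalate
Product: 9 4-[(1E,3S)-3-(4-hydroxy-2-methoxyphenyl)but-1-en-1-yl]-3-methoxyphenol
Conditions: NaOMe (2.2 equiv), MeOH–THF, 0 °C to rt; then AcOH (2.2 equiv)
Reagents that add atoms: none
Why: Zemplén-type transesterification of the two aryl esters, under which methoxide in methanol is far too weak a base to remove the benzylic-allylic hydrogen, so the centre and the alkene position should be kept.

**Step 7**
Reactants: 9 4-[(1E,3S)-3-(4-hydroxy-2-methoxyphenyl)but-1-en-1-yl]-3-methoxyphenol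
Product: 10 (S,E)-1,3-bis{2-methoxy-4-[(2-methylbut-3-yn-2-yl)oxy]phenyl}but-1-ene
Conditions: 3-chloro-3-methylbut-1-yne (3 equiv), DBU (3.2 equiv), CuCl2·2H2O (1 mol %), MeCN, 0 °C
Reagents that add atoms: 3-chloro-3-methylbut-1-yne, CC(C)(Cl)C#C
Why: copper-catalysed propargylic etherification, in which the copper acetylide ionises the tertiary chloride to a copper allenylidene that the phenoxide attacks at the tertiary carbon, a mild way to make both hindered aryl ethers.

**Step 8**
Reactants: 10 (S,E)-1,3-bis{2-methoxy-4-[(2-methylbut-3-yn-2-yl)oxy]phenyl}but-1-ene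
Product: 14 6-[(1E,3S)-3-(7-methoxy-2,2-dimethyl-2H-chromen-6-yl)but-1-en-1-yl]-7-methoxy-2,2-dimethyl-2H-chromene, via bis(allenylcyclohexadienone) 11 (not isolated), via bis(ortho-allenylphenol) 12 (not isolated), via bis(ortho-quinone methide) 13 (not isolated)
Conditions: o-xylene (0.02 M), argon, 140 °C
Reagents that add atoms: none
Why: Each aryl 1,1-dimethylpropargyl ether should undergo a thermal aromatic propargyl Claisen ([3,3]) shift to the free ortho carbon to give allenyl dienone 11, which enolises to 12; a [1,5]-hydrogen shift from O–H to the central allene carbon then gives the cis-dienone 13, whose oxa-6π electrocyclisation joins the carbonyl oxygen to the CMe2 terminus, makes the O1–C2 bond of each pyran and restores the benzene ring. The closest known reaction type is the thermal rearrangement of aryl 1,1-dimethylpropargyl ethers to 2,2-dimethyl-2H-chromenes, here run twofold in one molecule. Each six-membered pyran ring closes by a thermal disrotatory 6π electrocyclisation of a 1-oxatriene, for which the [1,5]-shift delivers the required cis geometry of the central C4a=C4 bond. No new stereocentre arises because C2 carries two methyl groups, and the (S) centre is untouched under neutral, metal-free conditions; in 13 the diene that flanks it is locked s-trans, so no sigmatropic hydrogen shift can erase it. The step needs regioselectivity between the two ortho carbons of each ring: the C–H para to the methoxy group must be taken and not the carbon between the two oxygens, and this is secured by the methoxy group, which the neighbouring side chain forces to turn its methyl over the carbon between the oxygens. The gem-dimethyl group speeds the [3,3] shift so that 140 °C should suffice, a temperature at which the E-alkene and both arenes should be stable.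

**Compound list**

1 | 4-hydroxy-2-methoxybenzaldehyde | COc1cc(O)ccc1C=O | starting material
2 | 4-formyl-3-methoxyphenyl pivalate | COc1cc(OC(=O)C(C)(C)C)ccc1C=O | intermediate
3 | bromochromium alkoxide adduct of 2 with the geminal dichromium reagent (diastereomer mixture, not isolated) | COc1cc(OC(=O)C(C)(C)C)ccc1C(O[Cr](Br)Br)C(Br)[Cr](Br)Br | intermediate
4 | (E)-4-(2-bromoethenyl)-3-methoxyphenyl pivalate | COc1cc(OC(=O)C(C)(C)C)ccc1/C=C/Br | intermediate
5 | rac-4-(1-hydroxyethyl)-3-methoxyphenyl pivalate | COc1cc(OC(=O)C(C)(C)C)ccc1C(C)O | intermediate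
6 | rac-1-[2-methoxy-4-(pivaloyloxy)phenyl]ethyl chlorosulfite (not isolated) | COc1cc(OC(=O)C(C)(C)C)ccc1C(C)OS(Cl)=O | intermediate
7 | rac-4-(1-chloroethyl)-3-methoxyphenyl pivalate | COc1cc(OC(=O)C(C)(C)C)ccc1C(C)Cl | intermediate
8 | 4-[(1E,3S)-3-[2-methoxy-4-(pivaloyloxy)phenyl]but-1-en-1-yl]-3-methoxyphenyl pivalate | COc1cc(OC(=O)C(C)(C)C)ccc1/C=C/[C@H](C)c1ccc(OC(=O)C(C)(C)C)cc1OC | intermediate
9 | 4-[(1E,3S)-3-(4-hydroxy-2-methoxyphenyl)but-1-en-1-yl]-3-methoxyphenol | COc1cc(O)ccc1/C=C/[C@H](C)c1ccc(O)cc1OC | intermediate
10 | (S,E)-1,3-bis{2-methoxy-4-[(2-methylbut-3-yn-2-yl)oxy]phenyl}but-1-ene | COc1cc(OC(C)(C)C#C)ccc1/C=C/[C@H](C)c1ccc(OC(C)(C)C#C)cc1OC | intermediate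
11 | bis(allenylcyclohexadienone): (S,E)-but-1-ene carrying at C1 and C3 a 3-methoxy-6-(3-methylbuta-1,2-dien-1-yl)cyclohexa-2,4-dien-1-on-4-yl ring (epimer mixture at the two transient ring sp3 carbons, not isolated) | COC1=CC(=O)C(C=C=C(C)C)C=C1/C=C/[C@H](C)C1=CC(C=C=C(C)C)C(=O)C=C1OC | intermediate
12 | (S,E)-1,3-bis[4-hydroxy-2-methoxy-5-(3-methylbuta-1,2-dien-1-yl)phenyl]but-1-ene (not isolated) | COc1cc(O)c(C=C=C(C)C)cc1/C=C/[C@H](C)c1cc(C=C=C(C)C)c(O)cc1OC | intermediate
13 | bis(ortho-quinone methide): (S,E)-but-1-ene carrying at C1 and C3 a 3-methoxy-6-[(Z)-3-methylbut-2-en-1-ylidene]cyclohexa-2,4-dien-1-on-4-yl ring (not isolated) | COC1=CC(=O)/C(=C\C=C(C)C)C=C1/C=C/[C@H](C)C1=C/C(=C/C=C(C)C)C(=O)C=C1OC | intermediate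
14 | 6-[(1E,3S)-3-(7-methoxy-2,2-dimethyl-2H-chromen-6-yl)but-1-en-1-yl]-7-methoxy-2,2-dimethyl-2H-chromene | COc1cc2c(cc1/C=C/[C@H](C)c1cc3c(cc1OC)OC(C)(C)C=C3)C=CC(C)(C)O2 | target

**Summary**

Total step count: 8. Longest linear sequence: 7 steps (steps 1, 3, 4, 5, 6, 7, 8).

Steps most likely to fail:

1. Step 5. Enantiocontrol may erode because both partners carry an ortho-methoxy group next to the bond being formed, and the benzylic chloride may lose hydrogen chloride or homocouple before it is intercepted. The fallback sets out from compound 2 and comes back at compound 8. Wittig methylenation of 2 (Ph3P=CH2, THF, −78 °C to 0 °C) should give the styrene 4-ethenyl-3-methoxyphenyl pivalate F1. Nickel-catalysed asymmetric hydrovinylation of F1 with ethene ([Ni(allyl)Br]2, chiral phosphoramidite ligand, NaB[3,5-(CF3)2C6H3]4, CH2Cl2, low temperature) should give (S)-4-(but-3-en-2-yl)-3-methoxyphenyl pivalate F2. Cross-metathesis of F2 with a further portion of F1 (second-generation Hoveyda–Grubbs catalyst, CH2Cl2, 40 °C) should give the E-alkene 8. In this variant the stereocentre comes from the hydrovinylation and the alkene from metathesis.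

2. Step 8. The sigmatropic shift may take the ortho carbon between the two oxygens on one or both rings, or the hot dienone may be intercepted intermolecularly. The fallback sets out from compound 9, bypasses 10, and comes back at compound 13, which closes to 14. Bisphenol 9 is heated with 3-methylbut-2-enal and phenylboronic acid (catalytic propionic acid, toluene, reflux, water removal). Ortho-specific condensation, directed electronically to the carbon para to the methoxy group, should give the bis(4-(2-methylprop-1-enyl)-2-phenyl-4H-1,3,2-benzodioxaborin) F3 (not isolated). F3 fragments thermally with loss of phenylboronic acid to the same bis(ortho-quinone methide) 13, and the same oxa-6π closure then makes the two O1–C2 bonds.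

3. Step 2. The olefination may proceed with incomplete E-selectivity, and the aldehyde may be reduced or pinacol-coupled by the divalent chromium. The fallback sets out from compound 2 and comes back at compound 4. Doebner–Knoevenagel condensation of 2 with malonic acid (pyridine, catalytic piperidine, 80 °C) should pass through 2-[2-methoxy-4-(pivaloyloxy)benzylidene]malonic acid F4 (not isolated) to (E)-3-[2-methoxy-4-(pivaloyloxy)phenyl]prop-2-enoic acid F5. Hunsdiecker-type bromodecarboxylation of F5 (N-bromosuccinimide, catalytic Et3N, CH2Cl2, rt) should give the E-alkenyl bromide 4.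

**Further compounds**

F1 | step 5 | 4-ethenyl-3-methoxyphenyl pivalate | COc1cc(OC(=O)C(C)(C)C)ccc1C=C
F2 | step 5 | (S)-4-(but-3-en-2-yl)-3-methoxyphenyl pivalate | C=C[C@H](C)c1ccc(OC(=O)C(C)(C)C)cc1OC
F3 | step 8 | (S,E)-1,3-bis[7-methoxy-4-(2-methylprop-1-enyl)-2-phenyl-4H-1,3,2-benzodioxaborin-6-yl]but-1-ene (mixture at the two acetal carbons, not isolated) | COc1cc2OB(c3ccccc3)OC(C=C(C)C)c2cc1/C=C/[C@H](C)c1cc2C(C=C(C)C)OB(c3ccccc3)Oc2cc1OC
F4 | step 2 | 2-[2-methoxy-4-(pivaloyloxy)benzylidene]malonic acid (not isolated) | COc1cc(OC(=O)C(C)(C)C)ccc1C=C(C(=O)O)C(=O)O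
F5 | step 2 | (E)-3-[2-methoxy-4-(pivaloyloxy)phenyl]prop-2-enoic acid | COc1cc(OC(=O)C(C)(C)C)ccc1/C=C/C(=O)O
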